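**Retrosynthetic overview**
1. The oxygen bridge, the ring-A C–Br bond and the two centres next to them come last, by transannular bromoetherification of a 1-substituted 4-methylcyclohex-3-en-1-ol.
2. Six-membered ring A comes from ring expansion of a 2-methylbicyclo[3.1.0]hexan-2-ol. The internal cyclopropane bond breaks and water enters at the quaternary carbon with inversion.
3. The bicyclo[3.1.0]hexanone comes from a catalyst-controlled intramolecular cyclopropanation of a diazo ketone. Its chain is built from a ring-B alkyne and but-3-en-2-ol.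
4. Ring B, with both of its centres, comes first. An acyclic dienol (methallyl alcohol + prenyl bromide) undergoes an enantioselective bromonium cyclisation that ends in a 1,2-hydride shift.
5. Order of rings: ring B, then the cyclopropane-fused five-membered ring, then six-membered ring A by expansion, then the oxygen bridge.

Assumption: for the chiral catalysts of steps 2 and 6, the antipode named is the one expected to give the drawn configuration; if the sense of induction is opposite, the mirror-image catalyst is used.

**Step 1**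
Reactants: 1 2-methylprop-2-en-1-ol (methallyl alcohol); 2 1-bromo-3-methylbut-2-ene (prenyl bromide)
Product: 4 6-methyl-2-methylidenehept-5-en-1-ol, via dilithiated methallyl alcohol 3 (not isolated)
Conditions: n-BuLi (2.2 equiv), TMEDA, Et2O/hexane, 0 °C to rt; then 2, −78 °C to rt; H2O
Reagents that add atoms: none
Why: Allylic dilithiation gives a symmetric allyl anion whose carbon end displaces the primary allylic bromide (dianion alkylation, SN2); no stereocentre is formed.

**Step 2**
Reactants: 4 6-methyl-2-methylidenehept-5-en-1-ol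
Product: 5 (1S,4S)-4-bromo-3,3-dimethylcyclohexane-1-carbaldehyde
Conditions: (R)-BINOL-derived thiophosphoramide Lewis base (10 mol %), DBDMH (0.55 equiv, both Br used), toluene/CH2Cl2 1:1, −78 °C; cold pH 7 buffer
Reagents that add atoms: 1,3-dibromo-5,5-dimethylhydantoin (DBDMH), CC1(C)N(Br)C(=O)N(Br)C1=O
Why: Proposed new method: the chiral sulfur Lewis base takes Br+ from DBDMH and hands it to one face of the trisubstituted alkene (sets C–Br as S); the 1,1-disubstituted alkene closes ring B through a chair with Br equatorial; the tertiary cation next to CH2OH is quenched by a semipinacol-type 1,2-hydride shift into the axial lobe, favoured torsionally and because the other lobe would push the carbinol carbon syn-axial to a methyl group, so CHO ends equatorial and trans to Br (1S) before ring flip or enolisation; the closest known reactions are the Lewis-base-catalysed asymmetric bromocyclisation of polyenes and the acid isomerisation of methallyl alcohol to isobutyraldehyde.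

**Step 3**
Reactants: 5 (1S,4S)-4-bromo-3,3-dimethylcyclohexane-1-carbaldehyde
Product: 6 (1S,4S)-1-bromo-4-ethynyl-2,2-dimethylcyclohexane
Conditions: Me3SiCHN2, LiN(i-Pr)2, THF, −78 °C; then 5, −78 °C to 0 °C; H2O
Reagents that add atoms: (trimethylsilyl)diazomethane, C[Si](C)(C)C=[N+]=[N-]
Why: In the Colvin rearrangement, fast addition at −78 °C, loss of silanolate and N2, and a 1,2-H shift of the alkylidene carbene turn CHO into C≡CH without touching the α-centre, which is no longer enolisable afterwards.

**Step 4**
Reactants: 6 (1S,4S)-1-bromo-4-ethynyl-2,2-dimethylcyclohexane; 7 but-3-en-2-ol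
Product: 8 5-[(1S,4S)-4-bromo-3,3-dimethylcyclohexyl]hex-5-en-2-one
Conditions: 7 (3 equiv), [CpRu(MeCN)3]PF6 (10 mol %), acetone, rt
Reagents that add atoms: none
Why: The Trost ruthenium-catalysed alkyne–allylic alcohol coupling (Alder-ene type, via a ruthenacyclopentene) bonds the internal alkyne carbon to the alkene CH2, and β-hydride elimination at the carbinol carbon releases an enol that becomes the methyl ketone; no new stereocentre is formed.

**Step 5**
Reactants: 8 5-[(1S,4S)-4-bromo-3,3-dimethylcyclohexyl]hex-5-en-2-one
Product: 10 5-[(1S,4S)-4-bromo-3,3-dimethylcyclohexyl]-1-diazohex-5-en-2-one, via trifluoroacetyl diketone 9 (not isolated)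
Conditions: LiN(SiMe3)2, THF, −78 °C; CF3CO2CH2CF3; then MsN3, Et3N, H2O, MeCN, rt
Reagents that add atoms: methanesulfonyl azide, CS(=O)(=O)N=[N+]=[N-]; 2,2,2-trifluoroethyl trifluoroacetate (into 9 only), O=C(OCC(F)(F)F)C(F)(F)F
Why: In the Danheiser detrifluoroacetylative diazo transfer, kinetic deprotonation at the methyl group and trifluoroacetylation activate only that carbon, so the terminal α-diazo ketone forms while the alkene and the hindered bromide are untouched.

**Step 6**
Reactants: 10 5-[(1S,4S)-4-bromo-3,3-dimethylcyclohexyl]-1-diazohex-5-en-2-one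
Product: 11 (1S,5R)-5-[(1S,4S)-4-bromo-3,3-dimethylcyclohexyl]bicyclo[3.1.0]hexan-2-one
Conditions: [Cu(MeCN)4]PF6 (5 mol %), (S,S)-t-Bu-box (6 mol %), CH2Cl2, slow addition of 10, rt
Reagents that add atoms: none
Why: In this intramolecular carbenoid cyclopropanation of an α-diazo ketone, the chiral copper carbene adds to one face of the tethered 1,1-disubstituted alkene under catalyst control (ring B is too remote to interfere) and the tether enforces cis fusion, which sets both cyclopropane centres as in the known isopropyl analogue, sabina ketone.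

**Step 7**
Reactants: 11 (1S,5R)-5-[(1S,4S)-4-bromo-3,3-dimethylcyclohexyl]bicyclo[3.1.0]hexan-2-one
Product: 12 (1S,2R,5R)-5-[(1S,4S)-4-bromo-3,3-dimethylcyclohexyl]-2-methylbicyclo[3.1.0]hexan-2-ol
Conditions: MeMgBr, Et2O, −40 to 0 °C; H2O (pH 7)
Reagents that add atoms: methylmagnesium bromide, C[Mg]Br
Why: Grignard 1,2-addition from the face away from the cyclopropane CH2 gives the tertiary cyclopropylcarbinol (2R); this centre is erased in step 8, so its ratio does not matter.

**Step 8**
Reactants: 12 (1S,2R,5R)-5-[(1S,4S)-4-bromo-3,3-dimethylcyclohexyl]-2-methylbicyclo[3.1.0]hexan-2-ol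
Product: 14 (1R,2R,4S)-2-bromo-4-[(1S,4S)-4-bromo-3,3-dimethylcyclohexyl]-1-methyl-7-oxabicyclo[2.2.1]heptane, via ring-expanded cyclohexenol 13 (not isolated)
Conditions: HClO4 (cat.), acetone/H2O 3:1, 0 °C; NaHCO3; then NBS (1.05 equiv), 0 °C
Reagents that add atoms: water, O; N-bromosuccinimide, O=C1CCC(=O)N1Br
Why: In the cyclopropylcarbinyl-to-homoallyl ring expansion (the thujane-to-p-menthane change known for sabinene hydrate to terpinen-4-ol), ionisation at the carbinol carbon breaks the internal cyclopropane bond while water attacks the quaternary carbon from the back (inversion, 1S in 13), which turns the five-membered ring into ring A under conditions where 13 ionises far more slowly than 12; NBS then places the bromonium ion anti to OH, and transannular anti attack at the tertiary carbon (bromoetherification) closes the bridge and sets the last two centres with Br endo.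

**Compound list**
1 | 2-methylprop-2-en-1-ol (methallyl alcohol) | CC(=C)CO | starting material
2 | 1-bromo-3-methylbut-2-ene (prenyl bromide) | CC(C)=CCBr | starting material
3 | dilithiated methallyl alcohol, LiCH2C(=CH2)CH2OLi | [Li]CC(=C)CO[Li] | intermediate
4 | 6-methyl-2-methylidenehept-5-en-1-ol | CC(C)=CCCC(=C)CO | intermediate
5 | (1S,4S)-4-bromo-3,3-dimethylcyclohexane-1-carbaldehyde (Br and CHO trans, both equatorial) | CC1(C)C[C@@H](C=O)CC[C@@H]1Br | intermediate
6 | (1S,4S)-1-bromo-4-ethynyl-2,2-dimethylcyclohexane | CC1(C)C[C@@H](C#C)CC[C@@H]1Br | intermediate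
7 | but-3-en-2-ol (racemic) | CC(O)C=C | starting material
8 | 5-[(1S,4S)-4-bromo-3,3-dimethylcyclohexyl]hex-5-en-2-one | CC1(C)C[C@@H](C(=C)CCC(C)=O)CC[C@@H]1Br | intermediate
9 | 7-[(1S,4S)-4-bromo-3,3-dimethylcyclohexyl]-1,1,1-trifluorooct-7-ene-2,4-dione | CC1(C)C[C@@H](C(=C)CCC(=O)CC(=O)C(F)(F)F)CC[C@@H]1Br | intermediate
10 | 5-[(1S,4S)-4-bromo-3,3-dimethylcyclohexyl]-1-diazohex-5-en-2-one | CC1(C)C[C@@H](C(=C)CCC(=O)C=[N+]=[N-])CC[C@@H]1Br | intermediate
11 | (1S,5R)-5-[(1S,4S)-4-bromo-3,3-dimethylcyclohexyl]bicyclo[3.1.0]hexan-2-one | CC1(C)C[C@@H]([C@]23CCC(=O)[C@H]2C3)CC[C@@H]1Br | intermediate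
12 | (1S,2R,5R)-5-[(1S,4S)-4-bromo-3,3-dimethylcyclohexyl]-2-methylbicyclo[3.1.0]hexan-2-ol (OH cis to the cyclopropane CH2) | CC1(C)C[C@@H]([C@]23CC[C@@](C)(O)[C@H]2C3)CC[C@@H]1Br | intermediate
13 | (1S)-1-[(1S,4S)-4-bromo-3,3-dimethylcyclohexyl]-4-methylcyclohex-3-en-1-ol | CC1(C)C[C@@H]([C@]2(O)CCC(C)=CC2)CC[C@@H]1Br | intermediate
14 | (1R,2R,4S)-2-bromo-4-[(1S,4S)-4-bromo-3,3-dimethylcyclohexyl]-1-methyl-7-oxabicyclo[2.2.1]heptane (Br endo) | CC1(C)C[C@@H]([C@@]23CC[C@@](C)(O2)[C@H](Br)C3)CC[C@@H]1Br | target

**Total steps:** 8. **Longest linear sequence:** 8.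

**Three steps most likely to fail**

**Step 2 (the new step).** The risks are low facial selectivity in the Br+ transfer, proton loss instead of the hydride shift, and hydride delivery to the wrong lobe.
- The fallback sets out from 4 and comes back at 5. It moves the stereochemical information from the catalyst into the substrate.
- Shi epoxidation of the trisubstituted alkene of 4 gives 4-[(2R)-3,3-dimethyloxiran-2-yl]-2-methylidenebutan-1-ol F1. Conditions are the D-fructose-derived ketone, KHSO5, buffered MeCN/H2O, 0 °C.
- Li2NiBr4 in THF opens F1 by SN2 attack at the secondary carbon, with inversion, to give (5S)-5-bromo-6-methyl-2-methylideneheptane-1,6-diol F2.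
- Ionising the tertiary hydroxyl of F2 (cat. TfOH, HFIP, 0 °C) with neighbouring-group help from bromine regenerates the same bromonium ion as a single enantiomer.
- That ion closes through the same chair and ends, like the acid isomerisation of 2-substituted allylic alcohols, in aldehyde 5.

**Step 8.** If the tertiary cation escapes before water attacks, the configuration at the carbinol carbon of 13 erodes, which gives a separable diastereomer of 14. Dienes and a hydride shift from the ring-B methine also become possible.
- The fallback sets out from 5 and comes back at 13. It builds ring A by metathesis rather than by expansion.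
- (3-Methylbut-3-en-1-yl)magnesium bromide at −78 °C gives 1-[(1S,4S)-4-bromo-3,3-dimethylcyclohexyl]-4-methylpent-4-en-1-ol F3.
- Dess–Martin periodinane gives 1-[(1S,4S)-4-bromo-3,3-dimethylcyclohexyl]-4-methylpent-4-en-1-one F4.
- Diol-catalysed asymmetric allylboration (allyl-B(O-i-Pr)2, (S)-3,3′-Br2-BINOL, toluene, −35 °C) gives (4S)-4-[(1S,4S)-4-bromo-3,3-dimethylcyclohexyl]-7-methylocta-1,7-dien-4-ol F5.
- Ring-closing metathesis with second-generation Grubbs catalyst gives 13. It is isolated and treated with NBS as in the second half of step 8.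

**Step 4.** The propargylic carbon is branched, so the linear (E)-enone may compete with the branched product, and the ruthenium catalyst may simply isomerise 7.
- The fallback sets out from 6 and comes back at 8. It fixes the regiochemistry by haloboration.
- B-bromo-9-BBN (CH2Cl2, 0 °C), then AcOH, gives (1S,4S)-1-bromo-4-(1-bromoethenyl)-2,2-dimethylcyclohexane F6.
- Negishi coupling with [2-(2-methyl-1,3-dioxolan-2-yl)ethyl]zinc bromide and Pd(dppf)Cl2 in THF reacts only at the alkenyl bromide. It gives 2-{3-[(1S,4S)-4-bromo-3,3-dimethylcyclohexyl]but-3-en-1-yl}-2-methyl-1,3-dioxolane F7.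
- PPTS in wet acetone frees ketone 8.

**Further compounds**
F1 | step 2 | 4-[(2R)-3,3-dimethyloxiran-2-yl]-2-methylidenebutan-1-ol | CC1(C)O[C@@H]1CCC(=C)CO
F2 | step 2 | (5S)-5-bromo-6-methyl-2-methylideneheptane-1,6-diol | CC(C)(O)[C@@H](Br)CCC(=C)CO
F3 | step 8 | 1-[(1S,4S)-4-bromo-3,3-dimethylcyclohexyl]-4-methylpent-4-en-1-ol (both carbinol epimers) | CC1(C)C[C@@H](C(O)CCC(C)=C)CC[C@@H]1Br
F4 | step 8 | 1-[(1S,4S)-4-bromo-3,3-dimethylcyclohexyl]-4-methylpent-4-en-1-one | CC1(C)C[C@@H](C(=O)CCC(C)=C)CC[C@@H]1Br
F5 | step 8 | (4S)-4-[(1S,4S)-4-bromo-3,3-dimethylcyclohexyl]-7-methylocta-1,7-dien-4-ol | CC1(C)C[C@@H]([C@@](O)(CC=C)CCC(C)=C)CC[C@@H]1Br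
F6 | step 4 | (1S,4S)-1-bromo-4-(1-bromoethenyl)-2,2-dimethylcyclohexane | CC1(C)C[C@@H](C(Br)=C)CC[C@@H]1Br
F7 | step 4 | 2-{3-[(1S,4S)-4-bromo-3,3-dimethylcyclohexyl]but-3-en-1-yl}-2-methyl-1,3-dioxolane | CC1(C)C[C@@H](C(=C)CCC2(C)OCCO2)CC[C@@H]1Br
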